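**Plan**

Numbering used throughout: spiro[4.5]decane, C1 = ring carbon bearing the side chain, C4 = CH(CH3), C5 = spiro carbon, C6 = allylic CH2, C7=C8(CH3), C9 = carbinol carbon, C10 = CH2; side chain from C1: Cb, C1', C2', C3', Ca, CH2OAc.
Retrosynthesis: C9–OH back to the enone and to allylic C–H oxidation; side chain cut at C1'–C2' (sulfone alkylation) and at C1–Cb (Ireland–Claisen from a C3 ester); then the cyclohexene is cut at C5–C6 and C9–C10.
Enabling feature: in the six-membered ring the methyl-bearing C7=C8 bond lies 1,4 to the spiro carbon C5 (cyclohex-3-ene, isoprene retron), and C5 is α to C1, where a temporary ketone makes C5=C10 an activated exocyclic dienophile.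
Forward: the cyclopentane comes first (from 3-methylcyclopentenone), the cyclohexene is closed onto it by the [4+2] step, the C1 ketone is relayed to a C3 allylic ester, the side chain is joined by [3,3] shift and sulfone alkylation, and C9 is oxidised last.
Stereochemistry: C4 by ligand-controlled CuH reduction; C5 from C4 (diene anti to methyl); temporary C3–O from C4 (epoxidation anti to methyl), passed suprafacially to C1 and Cb (boat Ireland–Claisen); Ca from (R)-3-bromo-2-methylpropan-1-ol; C9 by CBS reduction.

Key step: step 3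

Assumption: (S)-p-tol-BINAP is taken as the ligand enantiomer that gives the 3S ketone in step 1 and (R)-2-methyl-CBS-oxazaborolidine as the one that gives the 9S alcohol in step 19; if either sense is the reverse, the antipode is used.

**Route**

Step 1
Reactants: 1 3-methylcyclopent-2-en-1-one; 2 N,N-dimethylmethyleneiminium iodide
Product: 4 (2S,3S)-2-[(dimethylamino)methyl]-3-methylcyclopentan-1-one, via bis-enol diphenylsilane 3 (not isolated)
Conditions: CuCl (5 mol %), NaOtBu (5 mol %), (S)-p-tol-BINAP (5 mol %), Ph2SiH2 (0.55 equiv), toluene, 0 °C; then 2, CH2Cl2, 0 °C to rt; aq. NaHCO3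
Reagents that add atoms: none
Why: Asymmetric conjugate reduction by a monovalent copper hydride–p-tol-BINAP complex sets the methyl stereocentre by ligand control and stores the regiodefined C1–C2 enolate as a silyl enol ether, which undergoes Mannich aminomethylation at C2 (trans to methyl; this centre is lost in step 2).

Step 2
Reactants: 4
Product: 6 (S)-3-methyl-2-methylidenecyclopentan-1-one, via trimethylammonium iodide 5 (not isolated)
Conditions: MeI, Et2O, rt; then aq. NaHCO3/CH2Cl2, 0 °C; used at once as a cold CH2Cl2 solution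
Reagents that add atoms: none
Why: Quaternisation makes the amine a leaving group and mild-base E1cB elimination (Mannich-base route to α-methylene ketones) gives the exocyclic enone without touching C3 or moving the double bond into the ring.

Step 3
Reactants: 6; 7 isoprene (2-methylbuta-1,3-diene)
Product: 8 (4S,5R)-4,8-dimethylspiro[4.5]dec-7-en-1-one
Conditions: Me2AlCl (0.3 equiv), 7 (5 equiv), CH2Cl2, −78 to −20 °C
Reagents that add atoms: none
Why: Lewis-acid-catalysed normal-demand Diels–Alder reaction (concerted, asynchronous [4+2]): Me2AlCl on the C1 carbonyl lowers the LUMO of the s-cis enone and puts its largest coefficient on the exocyclic CH2 (C10), which bonds to the isoprene terminus next to the methyl-bearing carbon, so that C9–C10 and C5–C6 form in one suprafacial event. The closest known reaction type is the Lewis-acid-promoted spiroannulation of 2-methylenecycloalkanones with isoprene. The six-membered ring closes by [4+2] cycloaddition onto the exocyclic alkene and creates the quaternary spiro centre C5 with the C7=C8 bond 1,4 to it. C5 is the only new stereocentre and is controlled by the adjacent C4 methyl: the diene adds to the face of the methylene anti to it, which places C6 trans and C10 cis to that methyl as in the target. The step needs 1,4 ("para") over 1,3 regioselectivity, secured by the Lewis acid and the 2-methyl group of the diene, and facial selectivity, secured by the stereocentre next to the reacting carbon. It also needs suppression of enone dimerisation, secured by low temperature, excess diene and freshly made 6.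

Step 4
Reactants: 8
Product: 10 (4S,5R)-4,8-dimethylspiro[4.5]deca-2,7-dien-1-one, via trimethylsilyl enol ether 9 (not isolated)
Conditions: LDA, THF, −78 °C; TMSCl; then Pd(OAc)2 (10 mol %), O2 (1 atm), DMSO, rt
Reagents that add atoms: none
Why: Saegusa–Ito oxidation: enolisation can only occur at C2 because C5 is quaternary, and divalent palladium dehydrogenates the silyl enol ether to the C2=C3 enone while the isolated trisubstituted alkene is inert.

Step 5
Reactants: 10
Product: 11 2,3-epoxy-4,8-dimethylspiro[4.5]dec-7-en-1-one (epoxide on the C6 face and trans to the 4-methyl)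
Conditions: 30% H2O2, NaOH (0.3 equiv), MeOH, −10 to 0 °C, short reaction time
Reagents that add atoms: hydrogen peroxide, OO
Why: Weitz–Scheffer nucleophilic epoxidation is specific for the electron-poor C2=C3 bond; hydroperoxide adds to C3 anti to the adjacent C4 methyl, which sets C2 and C3, and the short cold reaction limits γ-deprotonation at C4.

Step 6
Reactants: 11
Product: 12 4,8-dimethylspiro[4.5]deca-1,7-dien-3-ol (3-OH on the C6 face and trans to the 4-methyl)
Conditions: N2H4·H2O (3 equiv), AcOH (1 equiv), MeOH, 0 °C to rt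
Reagents that add atoms: none
Why: Wharton transposition: the epoxy hydrazone fragments with loss of N2, moving the oxygen from C1 to C3 and the alkene to C1=C2; the C3–O bond is never broken, so its configuration is kept.

Step 7
Reactants: 13 (R)-3-bromo-2-methylpropan-1-ol
Product: 14 (R)-(3-bromo-2-methylpropoxy)(tert-butyl)diphenylsilane
Conditions: TBDPSCl, imidazole, DMF, rt
Reagents that add atoms: tert-butyl(chloro)diphenylsilane, CC(C)(C)[Si](Cl)(c1ccccc1)c1ccccc1
Why: Standard silylation of the primary alcohol; the stereocentre is not involved.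

Step 8
Reactants: 14; 15 methyl phenyl sulfone
Product: 17 (S)-tert-butyl{[2-methyl-4-(phenylsulfonyl)butyl]oxy}diphenylsilane, via lithiated methyl phenyl sulfone 16 (not isolated)
Conditions: 15 (2 equiv), n-BuLi, THF, −78 °C; then 14, DMPU, −78 to 40 °C
Reagents that add atoms: none
Why: SN2 alkylation of the α-sulfonyl carbanion by the primary bromide adds the carbon that becomes C2'; the β-stereocentre is not involved and excess carbanion suppresses double alkylation.

Step 9
Reactants: 12; 18 propanoyl chloride
Product: 19 4,8-dimethylspiro[4.5]deca-1,7-dien-3-yl propanoate (ester on the C6 face and trans to the 4-methyl)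
Conditions: pyridine, DMAP (cat.), CH2Cl2, 0 °C
Reagents that add atoms: none
Why: DMAP-catalysed acylation of the secondary allylic alcohol with retention at C3.

Step 10
Reactants: 19
Product: 22 (2S)-2-[(1R,4S,5R)-4,8-dimethylspiro[4.5]deca-2,7-dien-1-yl]propanoic acid, via silyl ketene acetal 20 (not isolated), via trimethylsilyl ester 21 (not isolated)
Conditions: LDA, THF/DMPU (4:1), −78 °C; TMSCl/Et3N; −78 to 60 °C; 1 M HCl
Reagents that add atoms: none
Why: Ireland–Claisen rearrangement: enolisation in THF/DMPU gives the ketene acetal with methyl cis to OSiMe3, and the [3,3] shift runs suprafacially from the C3–O face through the boat arrangement usual for ring-allylic esters (methyl and OSiMe3 turned away from the spiro ring), which sets C1 (side chain cis to C6 and trans to the C4 methyl) and Cb.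

Step 11
Reactants: 22
Product: 23 (2S)-2-[(1R,4S,5R)-4,8-dimethylspiro[4.5]deca-2,7-dien-1-yl]propan-1-ol
Conditions: LiAlH4, THF, 0 °C to rt
Reagents that add atoms: none
Why: Hydride reduction of the acid to the primary alcohol; the carboxylate is not enolised, so the α-stereocentre is kept.

Step 12
Reactants: 23
Product: 24 (1R,4S,5R)-1-[(2S)-1-iodopropan-2-yl]-4,8-dimethylspiro[4.5]deca-2,7-diene
Conditions: I2, PPh3, imidazole, CH2Cl2, 0 °C to rt
Reagents that add atoms: iodine, II
Why: Appel-type iodination of the primary alcohol; the neighbouring stereocentre is not involved.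

Step 13
Reactants: 24; 17
Product: 26 tert-butyl{[(2S,6R)-6-[(1S,4S,5R)-4,8-dimethylspiro[4.5]deca-2,7-dien-1-yl]-2-methyl-4-(phenylsulfonyl)heptyl]oxy}diphenylsilane (both epimers at the sulfone carbon), via lithiated sulfone 25 (not isolated)
Conditions: 17, n-BuLi, THF/HMPA, −78 °C; then 24, −78 °C to rt
Reagents that add atoms: none
Why: Alkylation of the α-sulfonyl carbanion with the β-branched primary iodide forms the C1'–C2' bond; no existing stereocentre is affected and the sulfone-bearing centre is removed in step 14.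

Step 14
Reactants: 26
Product: 27 tert-butyl{[(2S,6R)-6-[(1S,4S,5R)-4,8-dimethylspiro[4.5]deca-2,7-dien-1-yl]-2-methylheptyl]oxy}diphenylsilane
Conditions: Na(Hg) (6% Na), Na2HPO4, MeOH/THF, −20 to 0 °C
Reagents that add atoms: none
Why: Reductive desulfonylation by electron transfer replaces the sulfonyl group by hydrogen; isolated alkenes and the silyl ether are inert.

Step 15
Reactants: 27
Product: 28 tert-butyl{[(2S,6R)-6-[(1R,4S,5R)-4,8-dimethylspiro[4.5]dec-7-en-1-yl]-2-methylheptyl]oxy}diphenylsilane
Conditions: TsNHNH2 (excess), NaOAc, DME/H2O, reflux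
Reagents that add atoms: none
Why: Diimide reduction transfers H2 in a concerted syn fashion to the cis-disubstituted C2=C3 bond only; the trisubstituted C7=C8 bond is inert to diimide and no stereocentre is formed.

Step 16
Reactants: 28
Product: 29 (2S,6R)-6-[(1R,4S,5R)-4,8-dimethylspiro[4.5]dec-7-en-1-yl]-2-methylheptan-1-ol
Conditions: TBAF, THF, rt
Reagents that add atoms: none
Why: Fluoride cleavage of the silyl ether.

Step 17
Reactants: 29
Product: 30 (2S,6R)-6-[(1R,4S,5R)-4,8-dimethylspiro[4.5]dec-7-en-1-yl]-2-methylheptyl acetate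
Conditions: Ac2O, pyridine, DMAP (cat.), CH2Cl2, rt
Reagents that add atoms: acetic anhydride, CC(=O)OC(C)=O
Why: Acetylation of the only hydroxyl group installs the ester of the target before the secondary allylic alcohol exists.

Step 18
Reactants: 30
Product: 32 (2S,6R)-6-[(1R,4S,5S)-4,8-dimethyl-9-oxospiro[4.5]dec-7-en-1-yl]-2-methylheptyl acetate, via 9-hydroxy epimers 31 (not isolated)
Conditions: SeO2 (0.3 equiv), t-BuOOH (3 equiv), CH2Cl2, rt; then Dess–Martin periodinane, NaHCO3, CH2Cl2, rt
Reagents that add atoms: tert-butyl hydroperoxide, CC(C)(C)OO; selenium dioxide, O=[Se]=O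
Why: Riley oxidation: the ene step puts selenium on C7 and removes hydrogen from the ring CH2 on the more substituted alkene carbon (C9), and the [2,3] shift returns oxygen to C9 with the double bond back at C7=C8 (C6 cannot be oxidised by this mechanism); Dess–Martin oxidation then converges both C9 epimers and any enone already formed.

Step 19
Reactants: 32
Product: 33 (2S,6R)-6-[(1R,4S,5S,9S)-9-hydroxy-4,8-dimethylspiro[4.5]dec-7-en-1-yl]-2-methylheptyl acetate
Conditions: (R)-2-methyl-CBS-oxazaborolidine (0.3 equiv), catecholborane (1.5 equiv), toluene, −78 °C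
Reagents that add atoms: none
Why: Corey–Bakshi–Shibata reduction: the oxazaborolidine distinguishes the α-methylated alkenyl side (large) from the CH2 side (small) of the enone and delivers hydride 1,2 to set C9 by reagent control; the acetate is inert to catecholborane at low temperature.

**Compound list**

1 | 3-methylcyclopent-2-en-1-one | CC1=CC(=O)CC1 | starting material
2 | N,N-dimethylmethyleneiminium iodide | C=[N+](C)C.[I-] | starting material
3 | diphenylbis{[(3S)-3-methylcyclopent-1-en-1-yl]oxy}silane | C[C@H]1CCC(O[Si](c2ccccc2)(c3ccccc3)OC4=C[C@@H](C)CC4)=C1 | intermediate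
4 | (2S,3S)-2-[(dimethylamino)methyl]-3-methylcyclopentan-1-one | O=C1CC[C@H](C)[C@H]1CN(C)C | intermediate
5 | trimethylammonium iodide of 4 | O=C1CC[C@H](C)[C@H]1C[N+](C)(C)C.[I-] | intermediate
6 | (S)-3-methyl-2-methylidenecyclopentan-1-one | O=C1CC[C@H](C)C1=C | intermediate
7 | isoprene | C=CC(C)=C | starting material
8 | (4S,5R)-4,8-dimethylspiro[4.5]dec-7-en-1-one | O=C1CC[C@H](C)[C@@]12CC=C(C)CC2 | intermediate
9 | trimethylsilyl enol ether of 8 (C1=C2) | C[Si](C)(C)OC1=CC[C@H](C)[C@@]12CC=C(C)CC2 | intermediate
10 | (4S,5R)-4,8-dimethylspiro[4.5]deca-2,7-dien-1-one | O=C1C=C[C@H](C)[C@@]12CC=C(C)CC2 | intermediate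
11 | 2,3-epoxy-4,8-dimethylspiro[4.5]dec-7-en-1-one, epoxide trans to 4-methyl | O=C1[C@H]2O[C@H]2[C@H](C)[C@@]13CC=C(C)CC3 | intermediate
12 | 4,8-dimethylspiro[4.5]deca-1,7-dien-3-ol, 3-OH trans to 4-methyl | C1=C[C@@H](O)[C@H](C)[C@@]12CC=C(C)CC2 | intermediate
13 | (R)-3-bromo-2-methylpropan-1-ol | OC[C@@H](C)CBr | starting material
14 | (R)-(3-bromo-2-methylpropoxy)(tert-butyl)diphenylsilane | CC(C)(C)[Si](OC[C@@H](C)CBr)(c1ccccc1)c1ccccc1 | intermediate
15 | methyl phenyl sulfone | CS(=O)(=O)c1ccccc1 | starting material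
16 | lithio(phenylsulfonyl)methane | [Li]CS(=O)(=O)c1ccccc1 | intermediate
17 | (S)-tert-butyl{[2-methyl-4-(phenylsulfonyl)butyl]oxy}diphenylsilane | CC(C)(C)[Si](OC[C@@H](C)CCS(=O)(=O)c1ccccc1)(c1ccccc1)c1ccccc1 | intermediate
18 | propanoyl chloride | CCC(Cl)=O | starting material
19 | propanoate of 12 | C1=C[C@@H](OC(=O)CC)[C@H](C)[C@@]12CC=C(C)CC2 | intermediate
20 | trimethylsilyl ketene acetal of 19, methyl cis to OSiMe3 | C1=C[C@@H](O/C(O[Si](C)(C)C)=C/C)[C@H](C)[C@@]12CC=C(C)CC2 | intermediate
21 | trimethylsilyl ester of 22 | C[Si](C)(C)OC(=O)[C@@H](C)[C@H]1C=C[C@H](C)[C@@]12CC=C(C)CC2 | intermediate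
22 | (2S)-2-[(1R,4S,5R)-4,8-dimethylspiro[4.5]deca-2,7-dien-1-yl]propanoic acid | OC(=O)[C@@H](C)[C@H]1C=C[C@H](C)[C@@]12CC=C(C)CC2 | intermediate
23 | (2S)-2-[(1R,4S,5R)-4,8-dimethylspiro[4.5]deca-2,7-dien-1-yl]propan-1-ol | OC[C@@H](C)[C@H]1C=C[C@H](C)[C@@]12CC=C(C)CC2 | intermediate
24 | (1R,4S,5R)-1-[(2S)-1-iodopropan-2-yl]-4,8-dimethylspiro[4.5]deca-2,7-diene | IC[C@@H](C)[C@H]1C=C[C@H](C)[C@@]12CC=C(C)CC2 | intermediate
25 | α-lithio derivative of 17 | [Li]C(C[C@H](C)CO[Si](c1ccccc1)(c1ccccc1)C(C)(C)C)S(=O)(=O)c1ccccc1 | intermediate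
26 | coupled sulfone (epimers at the sulfone carbon) | C[C@H](CC(C[C@H](C)CO[Si](c3ccccc3)(c4ccccc4)C(C)(C)C)S(=O)(=O)c5ccccc5)[C@H]1C=C[C@H](C)[C@@]12CC=C(C)CC2 | intermediate
27 | silyl ether of the 2,7-diene with complete side chain | C[C@H](CCC[C@H](C)CO[Si](c3ccccc3)(c4ccccc4)C(C)(C)C)[C@H]1C=C[C@H](C)[C@@]12CC=C(C)CC2 | intermediate
28 | silyl ether of the 7-ene | C[C@H](CCC[C@H](C)CO[Si](c3ccccc3)(c4ccccc4)C(C)(C)C)[C@H]1CC[C@H](C)[C@@]12CC=C(C)CC2 | intermediate
29 | (2S,6R)-6-[(1R,4S,5R)-4,8-dimethylspiro[4.5]dec-7-en-1-yl]-2-methylheptan-1-ol | C[C@H](CCC[C@H](C)CO)[C@H]1CC[C@H](C)[C@@]12CC=C(C)CC2 | intermediate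
30 | (2S,6R)-6-[(1R,4S,5R)-4,8-dimethylspiro[4.5]dec-7-en-1-yl]-2-methylheptyl acetate | C[C@H](CCC[C@H](C)COC(C)=O)[C@H]1CC[C@H](C)[C@@]12CC=C(C)CC2 | intermediate
31 | 9-hydroxy derivative of 30 (both C9 epimers) | C[C@H](CCC[C@H](C)COC(C)=O)[C@H]1CC[C@H](C)[C@@]12CC=C(C)C(O)C2 | intermediate
32 | (2S,6R)-6-[(1R,4S,5S)-4,8-dimethyl-9-oxospiro[4.5]dec-7-en-1-yl]-2-methylheptyl acetate | C[C@H](CCC[C@H](C)COC(C)=O)[C@H]1CC[C@H](C)[C@@]12CC=C(C)C(=O)C2 | intermediate
33 | (2S,6R)-6-[(1R,4S,5S,9S)-9-hydroxy-4,8-dimethylspiro[4.5]dec-7-en-1-yl]-2-methylheptyl acetate | CC(=O)OC[C@@H](C)CCC[C@@H](C)[C@H]1CC[C@H](C)[C@@]12CC=C(C)[C@@H](O)C2 | target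

**Summary**

Total step count: 19. Longest linear sequence: 17 (steps 1–6 and 9–19).

Steps most likely to fail:

Step 10. The [3,3] shift at the neopentyl C1 terminus may be slow, so that the silyl ketene acetal decomposes before it rearranges, and leakage through the chair arrangement may erode the configuration at Cb. Fallback, setting out from 12 and returning at 23: 12 is heated with 1,1-dimethoxy-N,N-dimethylpropan-1-amine in xylene at 140 °C (Eschenmoser–Claisen rearrangement). The neutral ketene N,O-acetal has its methyl fixed cis to the allyl oxygen, the methyl-inside boat is excluded, and the chair on the C3–O face leads to the same configuration at both new centres, giving (2S)-N,N-dimethyl-2-[(1R,4S,5R)-4,8-dimethylspiro[4.5]deca-2,7-dien-1-yl]propanamide F1. LiEt3BH in THF then reduces the tertiary amide to alcohol 23.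

Step 18. The selenium ene step may show poor site selectivity between the ring CH2 (C9) and the C8 methyl, with over-oxidation or low conversion late in the route. Fallback, setting out from 30 and returning at 31: NOCl (isoamyl nitrite, HCl, −10 °C) adds across C7=C8 with nitrogen on C7 and chlorine on C8 to give the 8-chloro-7-oxime F2. Pyridine at 80 °C removes HCl toward C9 to give the conjugated 7-oxime of the 8-ene F3. TiCl3/NH4OAc in aqueous dioxane frees the regioisomeric enone, the 7-oxo-8-ene F4. t-BuOOH/DBU epoxidises its C8=C9 bond to the 8,9-epoxy-7-ketone F5. Buffered N2H4·H2O/AcOH (Wharton transposition) then moves the oxygen to C9 and the alkene back to C7=C8, giving 31, which is taken through the Dess–Martin and CBS operations as in the route.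

Step 6. Hydrazone formation at the hindered C1 ketone may be slow and material may be lost through side reactions of the fragmentation intermediate. Fallback, setting out from 11 and returning at 12: NaBH4 in MeOH reduces 11 to the 2,3-epoxy-1-ol F6 (either C1 epimer serves). 1,1'-Thiocarbonyldiimidazole/DMAP gives its O-(imidazole-1-carbothioate) F7. Bu3SnH/AIBN in benzene at 80 °C generates the C1 radical, which opens the neighbouring epoxide at C2–O, and the C3 alkoxy radical takes up hydrogen to give 12 with the C3 configuration unchanged (Barton–McCombie-type epoxide fragmentation).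

**Further compounds**

F1 | step 10 | (2S)-N,N-dimethyl-2-[(1R,4S,5R)-4,8-dimethylspiro[4.5]deca-2,7-dien-1-yl]propanamide | CN(C)C(=O)[C@@H](C)[C@H]1C=C[C@H](C)[C@@]12CC=C(C)CC2
F2 | step 18 | 8-chloro-7-(hydroxyimino) derivative of 30 | C[C@H](CCC[C@H](C)COC(C)=O)[C@H]1CC[C@H](C)[C@@]12CC(=NO)C(C)(Cl)CC2
F3 | step 18 | 7-(hydroxyimino)-8-ene isomer | C[C@H](CCC[C@H](C)COC(C)=O)[C@H]1CC[C@H](C)[C@@]12CC(=NO)C(C)=CC2
F4 | step 18 | 7-oxo-8-ene isomer of 32 | C[C@H](CCC[C@H](C)COC(C)=O)[C@H]1CC[C@H](C)[C@@]12CC(=O)C(C)=CC2
F5 | step 18 | 8,9-epoxy-7-ketone | C[C@H](CCC[C@H](C)COC(C)=O)[C@H]1CC[C@H](C)[C@@]12CC(=O)C3(C)OC3C2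
F6 | step 6 | 2,3-epoxy-4,8-dimethylspiro[4.5]dec-7-en-1-ol | OC1[C@H]2O[C@H]2[C@H](C)[C@@]13CC=C(C)CC3
F7 | step 6 | O-(imidazole-1-carbothioate) of F6 | S=C(OC1[C@H]2O[C@H]2[C@H](C)[C@@]13CC=C(C)CC3)n4ccnc4
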